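A direct plan would start from (−)-caryophyllene oxide A1, epoxidise its exocyclic alkene to diepoxide A2, open the spiro-epoxide to iodohydrin A3, join C13 to C7' of alkylidene triketone A4 by reductive nickel coupling to hydroxy triketone A5, close the pyran through the C8 alcohol to spiro-chromenedione A6 and isomerise the 4,5-epoxide to the Z-allylic alcohol.
Its weakest steps would be the nickel coupling (untested polarity reversal at the enone β-carbon, weak 1,3-induction at C7'), the epoxide isomerisation (a C3 ring hydrogen would have to be taken instead of a C12 methyl hydrogen, and the Z-alkene formed) and the peracid epoxidation setting C8 (modest facial bias on a flexible ring).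

The caryophyllane half is built, not bought. With C8 read as a latent ketone, the nine-membered ring is a cyclonon-5-enone (C8, C9, C1, C2, C3=C4) whose α,β-bond C9–C1 carries the cyclobutane: the retron of an oxy-Cope ring expansion. One anionic [3,3] shift of a cis-1-cyclobutenyl-2-vinylcyclopentanolate breaks C4–C8, forms C1–C2 and delivers the cyclobutane-fused nine-membered ring, the Z-C3=C4 alkene, C5–O in place and C1 by chirality transfer. A hetero-Diels–Alder reaction on the derived 8-methylene compound then closes the pyran in one concerted step. No polarity-reversed coupling, no epoxide isomerisation and no epoxidation at C8 remain.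

Key step: step 9

Remark: caryophyllane numbering is used throughout (C1/C9 ring fusion, C4 methyl-bearing carbon, C5 carbinol, C8 spiro carbon, C13 pyran CH2, C7' isobutyl-bearing carbon, primed numbers for the triketone ring); 3,3-dimethylcyclobutanone and 2,4,6-triisopropylbenzenesulfonohydrazide are taken as purchasable.

Step 1
Reactants: 1 2-methylcyclopent-2-en-1-one
Product: 2 (S)-2-methylcyclopent-2-en-1-ol
Conditions: (R)-2-methyl-CBS-oxazaborolidine (10 mol %), catecholborane (1.5 equiv), toluene, −78 °C; MeOH, aq NaOH wash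
Reagents that add atoms: none
Why: Corey–Bakshi–Shibata reduction, in which the α-methylated alkene arm is the large group on the oxazaborolidine–borane complex, so hydride reaches one carbonyl face and the carbinol (the later C8) is set as S.

Step 2
Reactants: 2 (S)-2-methylcyclopent-2-en-1-ol
Product: 3 (1S,2S,5R)-1-methyl-6-oxabicyclo[3.1.0]hexan-2-ol (epoxide oxygen cis to OH)
Conditions: VO(acac)2 (2 mol %), t-BuOOH (1.3 equiv), CH2Cl2, 0 °C
Reagents that add atoms: tert-butyl hydroperoxide, CC(C)(C)OO
Why: Hydroxyl-directed epoxidation, in which the vanadium alkoxide of the allylic alcohol delivers the peroxide oxygen to the alkene face syn to OH, so the future C4 and C5 are set from the carbinol centre.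

Step 3
Reactants: 3 syn-epoxy alcohol
Product: 4 (1R,5R)-1-methyl-6-oxabicyclo[3.1.0]hexan-2-one
Conditions: Dess–Martin periodinane (1.2 equiv), NaHCO3, CH2Cl2, 0 → 23 °C
Reagents that add atoms: none
Why: Dess–Martin oxidation under buffered, non-nucleophilic conditions gives the α,β-epoxy ketone without epoxide opening, and both epoxide carbons keep their configuration.

Step 4
Reactants: 4 epoxy ketone
Product: 5 (1R,2R,5R)-2-ethenyl-1-methyl-6-oxabicyclo[3.1.0]hexan-2-ol
Conditions: CH2=CHMgBr (1.5 equiv), CeCl3 (1.5 equiv), THF, −78 °C; aq NH4Cl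
Reagents that add atoms: vinylmagnesium bromide, C=C[Mg]Br
Why: 1,2-Addition of the vinylcerium reagent to the α,β-epoxy ketone from the face anti to the epoxide oxygen puts vinyl trans and OH cis to the epoxide, the arrangement that the next step requires.

Step 5
Reactants: 5 vinyl epoxy alcohol
Product: 6 (2S,3R)-2-ethenyl-3-hydroxy-2-methylcyclopentan-1-one
Conditions: BF3·OEt2 (20 mol %), CH2Cl2, −78 → −40 °C; aq NaHCO3
Reagents that add atoms: none
Why: Semipinacol rearrangement of a 2,3-epoxy alcohol, in which Lewis acid activation of the epoxide triggers a 1,2-shift of the vinyl group antiperiplanar to the breaking C4–O bond with inversion at C4, so the quaternary centre (vinyl trans and methyl cis to the C5 oxygen) and the C8 ketone arise stereospecifically.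

Step 6
Reactants: 6 hydroxy ketone
Product: 7 (2S,3R)-2-ethenyl-2-methyl-3-[(triisopropylsilyl)oxy]cyclopentan-1-one
Conditions: TIPSOTf (1.2 equiv), 2,6-lutidine (2 equiv), CH2Cl2, −78 → 0 °C
Reagents that add atoms: triisopropylsilyl trifluoromethanesulfonate, CC(C)[Si](C(C)C)(C(C)C)OS(=O)(=O)C(F)(F)F
Why: Silylation of the hindered aldol-type alcohol with a silyl triflate under conditions too mild for retro-aldol cleavage; the bulky silyl group is chosen because it resists oxygen-to-oxygen transfer in the alkoxide of step 9 and shields the lower ring face in step 8.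

Step 7
Reactants: 8 3,3-dimethylcyclobutan-1-one
Product: 9 N'-(3,3-dimethylcyclobutylidene)-2,4,6-triisopropylbenzenesulfonohydrazide
Conditions: 2,4,6-(i-Pr)3C6H2SO2NHNH2 (1.0 equiv), THF, 23 °C
Reagents that add atoms: 2,4,6-triisopropylbenzenesulfonohydrazide, CC(C)c1cc(C(C)C)c(S(=O)(=O)NN)c(C(C)C)c1
Why: Condensation of a symmetric ketone with an arylsulfonyl hydrazide gives the hydrazone for the Shapiro reaction with no regio- or stereochemical issue.

Step 8
Reactants: 9 sulfonylhydrazone (1.5 equiv); 7 silyloxy vinyl ketone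
Product: 11 (1R,2S,3R)-1-(3,3-dimethylcyclobut-1-en-1-yl)-2-ethenyl-2-methyl-3-[(triisopropylsilyl)oxy]cyclopentan-1-ol, via 3,3-dimethylcyclobut-1-enyllithium 10 (not isolated)
Conditions: 9, n-BuLi (3.0 equiv), THF/TMEDA, −78 → 0 °C; CeCl3 (1.6 equiv), −78 °C; then 7, −78 °C; aq NH4Cl
Reagents that add atoms: none
Why: The Shapiro reaction (double deprotonation, loss of sulfinate and N2) gives alkenyllithium 10, whose cerium derivative should add to the enolisable ketone without proton transfer and from the face that carries only the vinyl group, anti to the α-methyl and β-silyloxy groups, so C8 is set with cyclobutenyl and vinyl cis as step 9 requires.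

Step 9
Reactants: 11 cis-dialkenyl cyclopentanol
Product: 14 (1R,3Z,5R,9S)-4,11,11-trimethyl-5-[(triisopropylsilyl)oxy]bicyclo[7.2.0]undec-3-en-8-one, via potassium alkoxide 12 (not isolated), via potassium enolate 13 (not isolated)
Conditions: KH (1.5 equiv), 18-crown-6 (1.5 equiv), THF, 0 → 40 °C; then MeOH, 23 °C (C9 equilibration); aq NH4Cl
Reagents that add atoms: none
Why: Deprotonation gives potassium alkoxide 12, in which the oxyanion weakens the C4–C8 bond so that a concerted anionic oxy-Cope [3,3] shift breaks C4–C8 and joins the vinyl terminus C2 to the cyclobutene carbon C1, giving enolate 13; the closest known reaction type is the ring expansion of cis-1-alkenyl-2-vinylcyclopentanolates to cyclonon-5-enones, here with a cyclobutenyl arm whose strain adds driving force. The nine-membered ring is not closed end to end but arises by four-carbon enlargement of the cyclopentane (the two alkenyl arms bridge the breaking bond), and the cyclobutane emerges already fused at C1–C9. Because both arms sit on the same ring face, only the boat transition state with both arms turned over the ring is possible, which fixes C3=C4 as Z and the enolate as ring-cis. C1 is set by chirality transfer, since C2 can only reach the cyclobutene face that looks towards C4, and with the C5 oxygen anti to both arms this gives 1R next to the untouched 5R centre. C9 is set on protonation of 13 and equilibrated through the enolate (KOMe in MeOH) to the trans ring fusion (9S), which should be the more stable one. The step needs the [3,3] shift to outrun heterolytic loss of an allyl anion, a [1,3] shift and silyl transfer, which the unstabilised allyl anion, the enforced boat geometry and the bulky triisopropylsilyl group on a hindered tertiary alkoxide should secure.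

Step 10
Reactants: 14 bicyclic ketone
Product: 15 (1R,3Z,5R,9S)-4,11,11-trimethyl-8-methylidene-5-[(triisopropylsilyl)oxy]bicyclo[7.2.0]undec-3-ene
Conditions: Ph3PCH3Br (3 equiv), KOt-Bu (2.8 equiv), toluene, 23 → 80 °C
Reagents that add atoms: methyltriphenylphosphonium bromide, C[P+](c1ccccc1)(c1ccccc1)c1ccccc1.[Br-]
Why: Wittig methylenation of the ring ketone installs C13; C9 could epimerise under the basic ylide but already holds the trans ring fusion, and nothing else in the molecule is base-sensitive.

Step 11
Reactants: 16 2',4',6'-trihydroxyacetophenone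
Product: 17 2-acetyl-3-hydroxy-4,4,6,6-tetramethylcyclohex-2-ene-1,5-dione (acetylsyncarpic acid)
Conditions: MeI (6 equiv), NaOMe (5 equiv), MeOH, reflux; aq HCl
Reagents that add atoms: iodomethane, CI
Why: Exhaustive dearomative C-methylation of an acylphloroglucinol, in which the acetyl group blocks one ring carbon while the other two are alkylated until quaternary; no stereocentre is formed.

Step 12
Reactants: 17 acetylsyncarpic acid
Product: 18 syncarpic acid (5-hydroxy-2,2,6,6-tetramethylcyclohex-4-ene-1,3-dione)
Conditions: 6 M aq HCl, reflux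
Reagents that add atoms: none
Why: Acid-mediated retro-Claisen deacylation of the tricarbonylmethane releases acetic acid and leaves C2' as the only nucleophilic carbon.

Step 13
Reactants: 18 syncarpic acid (2 equiv); 19 3-methylbutanal (2.5 equiv); 15 silyloxy diene
Product: 21 (1R,3Z,5R,8S,9S,7'R)-5-[(triisopropylsilyl)oxy]caryophyll-3-ene spiro-fused at C8 to 4-isobutyl-6,6,8,8-tetramethyl-3,4-dihydro-2H-chromene-5,7(6H,8H)-dione (C8 = chromene C2; C13 = C3; C7' = C4), via alkylidene triketone 20 (not isolated)
Conditions: 18, 19, L-proline (20 mol %), toluene, 23 °C, 1 h; then 15, 100 °C, sealed tube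
Reagents that add atoms: none
Why: Knoevenagel condensation (with loss of water) gives the electron-poor 1-oxadiene 20, which adds in an inverse-electron-demand hetero-Diels–Alder reaction to the 1,1-disubstituted C8=C13 alkene (oxygen to the more substituted C8, C7' to C13, the trisubstituted Z-alkene being less reactive); C8 and C7' should be set together by approach to the methylene face turned away from the ring interior and the cyclobutane, with the slim C7H2 rather than the branched C9 lying under the bulky triketone ring, which places isobutyl trans to C9 on the pyran, and minor isomers would be removed by chromatography.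

Step 14
Reactants: 21 silyl-protected adduct
Product: 22 tomentodione O
Conditions: TBAF (3 equiv), AcOH (3 equiv), THF, 23 °C
Reagents that add atoms: none
Why: Fluoride cleavage of the silyl ether under acetic acid buffering frees the C5 allylic alcohol without acid- or base-induced change at the β-alkoxy enone, the alkenes or the bicycle.

**Compound list**
1 | 2-methylcyclopent-2-en-1-one | CC1=CCCC1=O | starting material
2 | (S)-2-methylcyclopent-2-en-1-ol | CC1=CCC[C@@H]1O | intermediate
3 | (1S,2S,5R)-1-methyl-6-oxabicyclo[3.1.0]hexan-2-ol | C[C@@]12O[C@@H]1CC[C@@H]2O | intermediate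
4 | (1R,5R)-1-methyl-6-oxabicyclo[3.1.0]hexan-2-one | C[C@@]12O[C@@H]1CCC2=O | intermediate
5 | (1R,2R,5R)-2-ethenyl-1-methyl-6-oxabicyclo[3.1.0]hexan-2-ol | C[C@@]12O[C@@H]1CC[C@@]2(O)C=C | intermediate
6 | (2S,3R)-2-ethenyl-3-hydroxy-2-methylcyclopentan-1-one | O=C1CC[C@@H](O)[C@]1(C)C=C | intermediate
7 | (2S,3R)-2-ethenyl-2-methyl-3-[(triisopropylsilyl)oxy]cyclopentan-1-one | O=C1CC[C@@H](O[Si](C(C)C)(C(C)C)C(C)C)[C@]1(C)C=C | intermediate
8 | 3,3-dimethylcyclobutan-1-one | CC1(C)CC(=O)C1 | starting material
9 | N'-(3,3-dimethylcyclobutylidene)-2,4,6-triisopropylbenzenesulfonohydrazide | CC1(C)CC(=NNS(=O)(=O)c2c(C(C)C)cc(C(C)C)cc2C(C)C)C1 | intermediate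
10 | 3,3-dimethylcyclobut-1-enyllithium | [Li]C1=CC(C)(C)C1 | intermediate
11 | (1R,2S,3R)-1-(3,3-dimethylcyclobut-1-en-1-yl)-2-ethenyl-2-methyl-3-[(triisopropylsilyl)oxy]cyclopentan-1-ol | O[C@@]1(C2=CC(C)(C)C2)CC[C@@H](O[Si](C(C)C)(C(C)C)C(C)C)[C@]1(C)C=C | intermediate
12 | potassium alkoxide of 11 | [K+].[O-][C@@]1(C2=CC(C)(C)C2)CC[C@@H](O[Si](C(C)C)(C(C)C)C(C)C)[C@]1(C)C=C | intermediate
13 | potassium C8=C9 enolate of 14 (ring-cis) | C/C1=C/C[C@@H]2/C(CC2(C)C)=C(/[O-])CC[C@H]1O[Si](C(C)C)(C(C)C)C(C)C.[K+] | intermediate
14 | (1R,3Z,5R,9S)-4,11,11-trimethyl-5-[(triisopropylsilyl)oxy]bicyclo[7.2.0]undec-3-en-8-one | C/C1=C/C[C@@H]2[C@H](CC2(C)C)C(=O)CC[C@H]1O[Si](C(C)C)(C(C)C)C(C)C | intermediate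
15 | (1R,3Z,5R,9S)-4,11,11-trimethyl-8-methylidene-5-[(triisopropylsilyl)oxy]bicyclo[7.2.0]undec-3-ene | C/C1=C/C[C@@H]2[C@H](CC2(C)C)C(=C)CC[C@H]1O[Si](C(C)C)(C(C)C)C(C)C | intermediate
16 | 2',4',6'-trihydroxyacetophenone | CC(=O)c1c(O)cc(O)cc1O | starting material
17 | acetylsyncarpic acid | CC(=O)C1=C(O)C(C)(C)C(=O)C(C)(C)C1=O | intermediate
18 | syncarpic acid (enol form) | CC1(C)C(O)=CC(=O)C(C)(C)C1=O | intermediate
19 | 3-methylbutanal | CC(C)CC=O | starting material
20 | 2,2,4,4-tetramethyl-6-(3-methylbutylidene)cyclohexane-1,3,5-trione | CC(C)CC=C1C(=O)C(C)(C)C(=O)C(C)(C)C1=O | intermediate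
21 | O-triisopropylsilyl tomentodione O (1R,3Z,5R,8S,9S,7'R) | C/C1=C/C[C@@H]2[C@H](CC2(C)C)[C@]2(CC[C@H]1O[Si](C(C)C)(C(C)C)C(C)C)C[C@@H](CC(C)C)C1=C(O2)C(C)(C)C(=O)C(C)(C)C1=O | intermediate
22 | tomentodione O | C/C1=C/C[C@@H]2[C@H](CC2(C)C)[C@]2(CC[C@H]1O)C[C@@H](CC(C)C)C1=C(O2)C(C)(C)C(=O)C(C)(C)C1=O | target

Total step count: 14. Longest linear sequence: 11 steps (steps 1–6, 8, 9, 10, 13, 14).

**Steps most likely to fail**

Step 9. The shift may be slowed by crowding at C1, which lies next to the gem-dimethyl carbon C11. Heterolytic fragmentation of the alkoxide at C4–C8, or silyl transfer to the tertiary alkoxide, could then overtake it. The fallback sets out from 7 and returns at 14, and fuses the cyclobutane on after an unhindered ring expansion. Vinylmagnesium bromide and CeCl3 would convert 7 into (1R,2S,3R)-1,2-diethenyl-2-methyl-3-[(triisopropylsilyl)oxy]cyclopentan-1-ol F1. The parent anionic oxy-Cope shift (KH, 18-crown-6) with Me3SiCl trapping of the regiodefined enolate would give silyl enol ether F2. Saegusa–Ito oxidation with Pd(OAc)2 in MeCN would give (2Z,5Z,7R)-6-methyl-7-[(triisopropylsilyl)oxy]cyclonona-2,5-dien-1-one F3. Enone–alkene [2+2] photocycloaddition of F3 with isobutene (hν, CH2Cl2, −40 °C) should place the CMe2 carbon on the β-carbon C1 (head-to-tail), and K2CO3 in MeOH would equilibrate the ring fusion to trans, giving 14. C1 would then rest only on the conformational bias of the ring, so its epimer would have to be separated.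

Step 13. Attack on the inner face of C8=C13, or leakage between the two orientations of the heterodiene, would erode selectivity at C8 and C7'. The encumbered heterodiene may also be consumed by a second molecule of 18 before it finds the alkene. The fallback sets out from 15 and returns at 21, and uses a flat, more reactive aromatic heterodiene, with the triketone ring made last by dearomatisation. 2,4-Dimethylbenzene-1,3,5-triol F4, 19 and 15 would be heated with ethylenediammonium diacetate in toluene at 80 °C. The o-quinone methide F5 formed in the flask should add to C8=C13 to give the 5,7-dihydroxy-6,8-dimethylchroman F6. Dearomative double C-methylation (MeI, NaOMe, MeOH) would then turn the phloroglucinol ring into the tetramethyl dione and give 21.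

Step 8. Incomplete Shapiro fragmentation, protonation of the strained alkenyllithium or enolisation of 7 would lower conversion. The fallback sets out from 8 and returns at 11, and reaches the same nucleophile by halogen–metal exchange. Ketone 8 would be converted with (PhO)3P, Br2 and Et3N in CH2Cl2 into 1-bromo-3,3-dimethylcyclobut-1-ene F7. Bromine–lithium exchange (t-BuLi, THF, −78 °C), transmetalation with CeCl3 and addition to 7 would give 11.

**Further compounds**
F1 | step 9 | (1R,2S,3R)-1,2-diethenyl-2-methyl-3-[(triisopropylsilyl)oxy]cyclopentan-1-ol | O[C@@]1(C=C)CC[C@@H](O[Si](C(C)C)(C(C)C)C(C)C)[C@]1(C)C=C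
F2 | step 9 | (1E,5Z,7R)-6-methyl-7-[(triisopropylsilyl)oxy]-1-[(trimethylsilyl)oxy]cyclonona-1,5-diene (both ring alkenes cis within the ring) | C/C1=C/CC/C=C(/O[Si](C)(C)C)CC[C@H]1O[Si](C(C)C)(C(C)C)C(C)C
F3 | step 9 | (2Z,5Z,7R)-6-methyl-7-[(triisopropylsilyl)oxy]cyclonona-2,5-dien-1-one | C/C1=C/C/C=C\C(=O)CC[C@H]1O[Si](C(C)C)(C(C)C)C(C)C
F4 | step 13 | 2,4-dimethylbenzene-1,3,5-triol | Cc1c(O)cc(O)c(C)c1O
F5 | step 13 | 3,5-dihydroxy-2,4-dimethyl-6-(3-methylbutylidene)cyclohexa-2,4-dien-1-one | CC(C)CC=C1C(=O)C(C)=C(O)C(C)=C1O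
F6 | step 13 | (1R,3Z,5R,8S,9S,7'R)-5-[(triisopropylsilyl)oxy]caryophyll-3-ene spiro-fused at C8 to 5,7-dihydroxy-4-isobutyl-6,8-dimethylchroman | C/C1=C/C[C@@H]2[C@H](CC2(C)C)[C@]2(CC[C@H]1O[Si](C(C)C)(C(C)C)C(C)C)C[C@@H](CC(C)C)c1c(O2)c(C)c(O)c(C)c1O
F7 | step 8 | 1-bromo-3,3-dimethylcyclobut-1-ene | BrC1=CC(C)(C)C1
A1 | direct plan | (−)-caryophyllene oxide | C[C@@]12CC[C@@H]3[C@H](CC3(C)C)C(=C)CC[C@H]1O2
A2 | direct plan | (1R,4R,5R,8R,9S)-4,5:8,13-diepoxycaryophyllane | C[C@@]12CC[C@@H]3[C@H](CC3(C)C)[C@@]4(CO4)CC[C@H]1O2
A3 | direct plan | (1R,4R,5R,8R,9S)-4,5-epoxy-13-iodocaryophyllan-8-ol | C[C@@]12CC[C@@H]3[C@H](CC3(C)C)[C@@](O)(CI)CC[C@H]1O2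
A4 | direct plan | 2,2,4,4-tetramethyl-6-(3-methylbutylidene)cyclohexane-1,3,5-trione | CC(C)CC=C1C(=O)C(C)(C)C(=O)C(C)(C)C1=O
A5 | direct plan | (1R,4R,5R,8S,9S,7'R)-hydroxy triketone from C13–C7' coupling | C[C@@]12CC[C@@H]3[C@H](CC3(C)C)[C@@](O)(C[C@@H](CC(C)C)C4=C(O)C(C)(C)C(=O)C(C)(C)C4=O)CC[C@H]1O2
A6 | direct plan | (1R,4R,5R,8S,9S,7'R)-4,5-epoxy spiro-chromenedione | C[C@@]12CC[C@@H]3[C@H](CC3(C)C)[C@]3(CC[C@H]1O2)C[C@@H](CC(C)C)C1=C(O3)C(C)(C)C(=O)C(C)(C)C1=O
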